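**Strategy.** The route exploits the 1,3-relationship of C8a–O1 and C7–OH across the prenylated C8 of ring A: ring A is carried as a cyclohexane-1,3-dione (C6–OMe on its saturated part) and aromatized last. The pyran ring (O1, C2, C3, C4, C4a, C8a) is disconnected into the ring B aldehyde (C2=O1) and a 4-vinyl-1,3-bis(silyloxy)cyclohexa-1,3-diene (C3=C4–C4a=C8a). One catalytic asymmetric oxa-Diels–Alder reaction forms C2–C3 and O1–C8a and sets C2; fluoride then expels the silanol from C8a, ring A tautomerizes to the phenol and all silyl groups fall off, giving the target directly.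

Key step: step 9

Remarks on the chemistry (one line each):
- Atoms are named by their positions in the target (O1, C2, C3, C4, C4a, C5–C8, C8a; ring B primed). TBS = tert-butyldimethylsilyl, prenyl = 3-methylbut-2-en-1-yl.
- CrCl(C27H29NO2) is the chloride complex of trivalent chromium with the dianionic tridentate Schiff base of 3-(1-adamantyl)-2-hydroxy-5-methylbenzaldehyde and cis-1-aminoindan-2-ol.
- Assumption: the ligand antipode that directs attack to the Si face of aldehyde 11 (Si-face attack corresponds to 2S) is taken to be the one from (1S,2R)-1-aminoindan-2-ol; if the sense proves opposite, the (1R,2S) ligand is used.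
- Compounds 2–7 are racemic at C6, which is erased on aromatization. Compounds 5 and 6 are drawn with the ketone at C8a; the silyl-transposed vinylogous ester (ketone at C7) would give the same cation in step 5 and so converges.

Step 1
Reactants: 1 4-methoxybenzene-1,3-diol
Product: 2 4-methoxycyclohexane-1,3-dione
Conditions: H2 (4 atm), 5% Rh/Al2O3, NaOH (1.1 equiv), H2O, 50 °C; then HCl to pH 3
Reagents that add atoms: none
Why: Partial catalytic hydrogenation of a resorcinol monoanion should stop at the enolate of the cyclohexane-1,3-dione (the classical dihydroresorcinol synthesis), and the new C6 centre is racemic and later erased.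

Step 2
Reactants: 2 4-methoxycyclohexane-1,3-dione
Product: 3 4-methoxy-2-(3-methylbut-2-en-1-yl)cyclohexane-1,3-dione
Conditions: prenyl bromide, KOH (1 equiv), H2O, 0 °C to rt
Reagents that add atoms: prenyl bromide (1-bromo-3-methylbut-2-ene), CC(C)=CCBr
Why: C-Alkylation of the 1,3-dione enolate at the carbon between the carbonyls (future C8) with an allylic bromide in water, where solvation of the enolate oxygens favours C- over O-alkylation, should place the prenyl group between the two future ring A oxygens without regiochemical ambiguity; the C8 and C6 centres are not controlled and are erased later.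

Step 3
Reactants: 3 4-methoxy-2-(3-methylbut-2-en-1-yl)cyclohexane-1,3-dione
Product: 4 1,3-bis(tert-butyldimethylsilyloxy)-6-methoxy-2-(3-methylbut-2-en-1-yl)cyclohexa-1,3-diene
Conditions: TBSOTf (2.3 equiv), Et3N (3 equiv), Et2O, 0 °C to rt
Reagents that add atoms: tert-butyldimethylsilyl trifluoromethanesulfonate (TBSOTf), CC(C)(C)[Si](C)(C)OS(=O)(=O)C(F)(F)F
Why: Exhaustive soft enolization of the 1,3-dione (O-silylation, second O-silylation to a 1,3-bis(silyloxy)allyl cation, amine deprotonation) should give the cross-conjugated bis(silyl dienol ether), the proton being taken from the free C4a methylene and not from the methoxy-bearing C6 methine, whose C–H is held near the plane of the cation by A(1,2) strain between OMe and the adjacent silyloxy group.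

Step 4
Reactants: 4 1,3-bis(tert-butyldimethylsilyloxy)-6-methoxy-2-(3-methylbut-2-en-1-yl)cyclohexa-1,3-diene
Product: 6 (6E)-3-(tert-butyldimethylsilyloxy)-6-ethylidene-4-methoxy-2-(3-methylbut-2-en-1-yl)cyclohex-2-en-1-one, via β-methoxy ketone 5 (not isolated)
Conditions: MeCH(OMe)2, TMSOTf (5 mol %), CH2Cl2, –78 °C; then DBU, 0 °C to rt
Reagents that add atoms: acetaldehyde dimethyl acetal (1,1-dimethoxyethane), COC(C)OC
Why: Mukaiyama aldol-type addition of the diene terminus C4a (the only unsubstituted nucleophilic carbon, C8 being blocked by the prenyl group) to the oxocarbenium ion from the acetal should give the β-methoxy ketone, and E1cB loss of methanol with DBU should give the conjugated (E)-ethylidene ketone that carries C4 and C3 on C4a.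

Step 5
Reactants: 6 (6E)-3-(tert-butyldimethylsilyloxy)-6-ethylidene-4-methoxy-2-(3-methylbut-2-en-1-yl)cyclohex-2-en-1-one
Product: 7 1,3-bis(tert-butyldimethylsilyloxy)-4-ethenyl-6-methoxy-2-(3-methylbut-2-en-1-yl)cyclohexa-1,3-diene
Conditions: TBSOTf (1.2 equiv), Et3N (2 equiv), Et2O, –78 to 0 °C
Reagents that add atoms: tert-butyldimethylsilyl trifluoromethanesulfonate (TBSOTf), CC(C)(C)[Si](C)(C)OS(=O)(=O)C(F)(F)F
Why: Soft enolization of the α-alkylidene ketone to a 2-silyloxydiene should occur by O-silylation to a bis(silyloxy)pentadienyl cation followed by removal of a proton from the ethylidene methyl group (γ-deprotonation), the methoxy-bearing C6–H being misaligned as in step 3.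

Step 6
Reactants: 8 2-bromo-3-hydroxy-4-methoxybenzaldehyde
Product: 9 2-bromo-3,4-dihydroxybenzaldehyde
Conditions: BBr3 (2.5 equiv), CH2Cl2, –78 °C to rt; then H2O
Reagents that add atoms: none
Why: Lewis acid cleavage of the aryl methyl ether with BBr3 (assisted by the neighbouring hydroxyl through a cyclic aryl borate that is hydrolysed on work-up) should free the catechol while the aldehyde and the aryl bromide are untouched.

Step 7
Reactants: 9 2-bromo-3,4-dihydroxybenzaldehyde
Product: 10 2-bromo-3,4-bis(tert-butyldimethylsilyloxy)benzaldehyde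
Conditions: TBSCl (2.5 equiv), imidazole, DMF, rt
Reagents that add atoms: tert-butyldimethylsilyl chloride (TBSCl), CC(C)(C)[Si](C)(C)Cl
Why: Standard silylation of both phenols gives ethers that should tolerate the Stille coupling and the Lewis acid of step 9 and that leave with fluoride, so that no strong acid or hydrogenolysis is needed near the prenyl groups and the benzylic C2–O1 bond.

Step 8
Reactants: 10 2-bromo-3,4-bis(tert-butyldimethylsilyloxy)benzaldehyde
Product: 11 3,4-bis(tert-butyldimethylsilyloxy)-2-(3-methylbut-2-en-1-yl)benzaldehyde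
Conditions: prenylSnBu3, Pd2(dba)3 (2.5 mol %), P(2-furyl)3, toluene, 100 °C
Reagents that add atoms: tributyl(3-methylbut-2-en-1-yl)stannane, CCCC[Sn](CCCC)(CCCC)CC=C(C)C
Why: Stille coupling of the aryl bromide (activated by the ortho formyl group) with the prenylstannane under neutral conditions should spare the aryl silyl ethers and the aldehyde, transfer through the α-carbon giving the linear prenyl group at C2'.

Step 9
Reactants: 7 1,3-bis(tert-butyldimethylsilyloxy)-4-ethenyl-6-methoxy-2-(3-methylbut-2-en-1-yl)cyclohexa-1,3-diene; 11 3,4-bis(tert-butyldimethylsilyloxy)-2-(3-methylbut-2-en-1-yl)benzaldehyde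
Product: 13 (2S)-2-[3,4-dihydroxy-2-(3-methylbut-2-en-1-yl)phenyl]-6-methoxy-8-(3-methylbut-2-en-1-yl)-3,4-dihydro-2H-chromen-7-ol, via cycloadduct 12 (not isolated)
Conditions: CrCl(C27H29NO2) (10 mol %), 4 Å MS, t-BuOMe, rt; then Bu4NF, AcOH, THF, 0 °C to rt
Reagents that add atoms: none
Why: Proposed new method: the chiral Lewis acid of trivalent chromium binds the formyl oxygen of 11, and the exocyclic 1-silyloxydiene of 7 (C3=C4–C4a=C8a) adds in an asynchronous [4+2] cycloaddition in which the free CH2 terminus C3, activated by both silyloxy groups, bonds to C2 and the carbonyl oxygen bonds to the silyloxy-bearing C8a. The closest known reaction type is the enantioselective oxa-Diels–Alder reaction of aldehydes with 1-alkoxy- and silyloxydienes under chromium Schiff-base catalysis, followed by the eliminative unmasking known from cyclocondensations of 1-methoxy-3-silyloxybutadiene, extended here to a diene whose oxygenated terminus is fully substituted and belongs to a dihydroresorcinol bis(silyl enol ether). The pyran ring (O1, C2, C3, C4, C4a, C8a) closes by this intermolecular hetero-[4+2] cycloaddition, suprafacial on both partners, and no other ring is formed. C2 is the only new stereocentre that survives and it is set by the catalyst through Si-face attack on the aldehyde, which corresponds to 2S, while the C8a ketal centre and the racemic C6 centre only give diastereomers that converge on aromatization. Buffered fluoride then cleaves the C7 silyl enol ether, the enolate expels silanolate from C8a (E1cB), ring A tautomerizes to the phenol (C6–H to O7, C5–H to C4) and the remaining silyl ethers are removed without strong acid, so the 4'-oxygenated benzylic C2–O1 bond should not ionize. The step needs site selectivity for the exocyclic diene over the endocyclic 1,3-bis(silyloxy)diene, secured because both termini of the latter (C7 and C4a) are fully substituted, and chemoselectivity over a carbonyl-ene reaction of the aldehyde with its own ortho prenyl group, secured by the much higher nucleophilicity of the triene and the mild Lewis acid.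

Compound list
1 | 4-methoxybenzene-1,3-diol (4-methoxyresorcinol) | COc1ccc(O)cc1O | starting material
2 | 4-methoxycyclohexane-1,3-dione (racemic, drawn as diketone) | COC1CCC(=O)CC1=O | intermediate
3 | 4-methoxy-2-(3-methylbut-2-en-1-yl)cyclohexane-1,3-dione (racemic, tautomer mixture) | COC1CCC(=O)C(CC=C(C)C)C1=O | intermediate
4 | 1,3-bis(tert-butyldimethylsilyloxy)-6-methoxy-2-(3-methylbut-2-en-1-yl)cyclohexa-1,3-diene (racemic) | COC1CC=C(O[Si](C)(C)C(C)(C)C)C(CC=C(C)C)=C1O[Si](C)(C)C(C)(C)C | intermediate
5 | 3-(tert-butyldimethylsilyloxy)-4-methoxy-6-(1-methoxyethyl)-2-(3-methylbut-2-en-1-yl)cyclohex-2-en-1-one (diastereomer mixture, not isolated) | COC(C)C1CC(OC)C(O[Si](C)(C)C(C)(C)C)=C(CC=C(C)C)C1=O | intermediate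
6 | (6E)-3-(tert-butyldimethylsilyloxy)-6-ethylidene-4-methoxy-2-(3-methylbut-2-en-1-yl)cyclohex-2-en-1-one (racemic) | C/C=C1\CC(OC)C(O[Si](C)(C)C(C)(C)C)=C(CC=C(C)C)C1=O | intermediate
7 | 1,3-bis(tert-butyldimethylsilyloxy)-4-ethenyl-6-methoxy-2-(3-methylbut-2-en-1-yl)cyclohexa-1,3-diene (racemic) | COC1CC(C=C)=C(O[Si](C)(C)C(C)(C)C)C(CC=C(C)C)=C1O[Si](C)(C)C(C)(C)C | intermediate
8 | 2-bromo-3-hydroxy-4-methoxybenzaldehyde | COc1ccc(C=O)c(Br)c1O | starting material
9 | 2-bromo-3,4-dihydroxybenzaldehyde | O=Cc1ccc(O)c(O)c1Br | intermediate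
10 | 2-bromo-3,4-bis(tert-butyldimethylsilyloxy)benzaldehyde | O=Cc1ccc(O[Si](C)(C)C(C)(C)C)c(O[Si](C)(C)C(C)(C)C)c1Br | intermediate
11 | 3,4-bis(tert-butyldimethylsilyloxy)-2-(3-methylbut-2-en-1-yl)benzaldehyde | O=Cc1ccc(O[Si](C)(C)C(C)(C)C)c(O[Si](C)(C)C(C)(C)C)c1CC=C(C)C | intermediate
12 | (2S)-2-[3,4-bis(tert-butyldimethylsilyloxy)-2-(3-methylbut-2-en-1-yl)phenyl]-7,8a-bis(tert-butyldimethylsilyloxy)-6-methoxy-8-(3-methylbut-2-en-1-yl)-3,5,6,8a-tetrahydro-2H-chromene (mixture at C6 and C8a, not isolated) | COC1CC2=CC[C@@H](c3ccc(O[Si](C)(C)C(C)(C)C)c(O[Si](C)(C)C(C)(C)C)c3CC=C(C)C)OC2(O[Si](C)(C)C(C)(C)C)C(CC=C(C)C)=C1O[Si](C)(C)C(C)(C)C | intermediate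
13 | (2S)-2-[3,4-dihydroxy-2-(3-methylbut-2-en-1-yl)phenyl]-6-methoxy-8-(3-methylbut-2-en-1-yl)-3,4-dihydro-2H-chromen-7-ol | COc1cc2c(c(CC=C(C)C)c1O)O[C@H](c1ccc(O)c(O)c1CC=C(C)C)CC2 | target

Total step count: 9. Longest linear sequence: 6 steps (steps 1, 2, 3, 4, 5 and 9); the ring B branch is steps 6, 7, 8 and 9.

Steps most likely to fail

1. Step 9 (proposed new method). What may go wrong: the cycloaddition may be too slow with the hindered, electron-rich aldehyde, so that the triene loses methanol or a silyl group under the Lewis acid and aromatizes first. The addition may also turn stepwise and stall as an open-chain aldol, facial selectivity may be insufficient, or the ring may open at the hemiketal stage during unmasking. The fallback uses only known reactions, sets out from 4 and 11 and returns at 13; it gives up the cycloaddition and closes the pyran ring through a phenol oxygen instead. DDQ dehydrogenates 4 to the arene 1,3-bis(tert-butyldimethylsilyloxy)-4-methoxy-2-prenylbenzene F1, and Bu4NF frees 4-methoxy-2-prenylbenzene-1,3-diol F2. Vinylmagnesium bromide adds to 11 to give the racemic allylic alcohol 1-[3,4-bis(tert-butyldimethylsilyloxy)-2-prenylphenyl]prop-2-en-1-ol F3, which MnO2 oxidizes to the aryl vinyl ketone 1-[3,4-bis(tert-butyldimethylsilyloxy)-2-prenylphenyl]prop-2-en-1-one F4. Friedel–Crafts conjugate addition of F2 to F4 under Sc(OTf)3 catalysis, through the carbon ortho and para to the two hydroxyls (future C4a), gives the ketone 1-[3,4-bis(tert-butyldimethylsilyloxy)-2-prenylphenyl]-3-(2,4-dihydroxy-5-methoxy-3-prenylphenyl)propan-1-one F5. Corey–Bakshi–Shibata reduction with the (S)-oxazaborolidine and BH3·SMe2 gives the (R)-carbinol (1R)-1-[3,4-bis(tert-butyldimethylsilyloxy)-2-prenylphenyl]-3-(2,4-dihydroxy-5-methoxy-3-prenylphenyl)propan-1-ol F6. Mitsunobu cyclization (PPh3, DIAD) through the hydroxyl on the future C8a, with inversion, gives the flavan (2S)-2-[3,4-bis(tert-butyldimethylsilyloxy)-2-prenylphenyl]-6-methoxy-8-prenylchroman-7-ol F7, and Bu4NF gives 13.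

2. Step 3. What may go wrong: the second enolization may run toward the methoxy-bearing carbon and give the wrong diene, or methanol may be lost with aromatization. The fallback sets out from 3 and returns at 4, replacing the one-pot soft enolization by a stepwise kinetic sequence through a regiodefined intermediate. Monosilylation (TBSCl, Et3N) gives the vinylogous silyl esters; the isomer with the ketone next to the ring CH2, 3-(tert-butyldimethylsilyloxy)-4-methoxy-2-prenylcyclohex-2-en-1-one F8, is separated, and the other isomer is recycled by hydrolysis to 3. LDA at –78 °C deprotonates F8 at its only α' position (C4a), and TBSCl traps the enolate as 4.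

3. Step 4. What may go wrong: DBU may deprotonate at C6 and tautomerize the ethylidene ketone irreversibly to an aromatic ethylresorcinol silyl ether, the elimination may be incomplete, or the vinylogous silyl ester may hydrolyse. The fallback sets out from 4 and returns at 7, using a vinyl cation equivalent so that no ethylidene ketone and no amidine base are involved. Mukaiyama aldol addition of 4 to (phenylselanyl)acetaldehyde (BF3·OEt2, –78 °C) gives the β-hydroxy selenide 3-(tert-butyldimethylsilyloxy)-6-[1-hydroxy-2-(phenylselanyl)ethyl]-4-methoxy-2-prenylcyclohex-2-en-1-one F9. MsCl and Et3N effect reductive elimination to the α'-vinyl ketone 3-(tert-butyldimethylsilyloxy)-6-ethenyl-4-methoxy-2-prenylcyclohex-2-en-1-one F10. LDA then removes the doubly activated C4a–H and TBSCl gives 7.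

Further compounds
F1 | step 9 | 1,3-bis(tert-butyldimethylsilyloxy)-4-methoxy-2-(3-methylbut-2-en-1-yl)benzene | COc1ccc(O[Si](C)(C)C(C)(C)C)c(CC=C(C)C)c1O[Si](C)(C)C(C)(C)C
F2 | step 9 | 4-methoxy-2-(3-methylbut-2-en-1-yl)benzene-1,3-diol | COc1ccc(O)c(CC=C(C)C)c1O
F3 | step 9 | 1-[3,4-bis(tert-butyldimethylsilyloxy)-2-(3-methylbut-2-en-1-yl)phenyl]prop-2-en-1-ol (racemic) | C=CC(O)c1ccc(O[Si](C)(C)C(C)(C)C)c(O[Si](C)(C)C(C)(C)C)c1CC=C(C)C
F4 | step 9 | 1-[3,4-bis(tert-butyldimethylsilyloxy)-2-(3-methylbut-2-en-1-yl)phenyl]prop-2-en-1-one | C=CC(=O)c1ccc(O[Si](C)(C)C(C)(C)C)c(O[Si](C)(C)C(C)(C)C)c1CC=C(C)C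
F5 | step 9 | 1-[3,4-bis(tert-butyldimethylsilyloxy)-2-(3-methylbut-2-en-1-yl)phenyl]-3-[2,4-dihydroxy-5-methoxy-3-(3-methylbut-2-en-1-yl)phenyl]propan-1-one | COc1cc(CCC(=O)c2ccc(O[Si](C)(C)C(C)(C)C)c(O[Si](C)(C)C(C)(C)C)c2CC=C(C)C)c(O)c(CC=C(C)C)c1O
F6 | step 9 | (1R)-1-[3,4-bis(tert-butyldimethylsilyloxy)-2-(3-methylbut-2-en-1-yl)phenyl]-3-[2,4-dihydroxy-5-methoxy-3-(3-methylbut-2-en-1-yl)phenyl]propan-1-ol | COc1cc(CC[C@@H](O)c2ccc(O[Si](C)(C)C(C)(C)C)c(O[Si](C)(C)C(C)(C)C)c2CC=C(C)C)c(O)c(CC=C(C)C)c1O
F7 | step 9 | (2S)-2-[3,4-bis(tert-butyldimethylsilyloxy)-2-(3-methylbut-2-en-1-yl)phenyl]-6-methoxy-8-(3-methylbut-2-en-1-yl)-3,4-dihydro-2H-chromen-7-ol | COc1cc2c(c(CC=C(C)C)c1O)O[C@H](c1ccc(O[Si](C)(C)C(C)(C)C)c(O[Si](C)(C)C(C)(C)C)c1CC=C(C)C)CC2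
F8 | step 3 | 3-(tert-butyldimethylsilyloxy)-4-methoxy-2-(3-methylbut-2-en-1-yl)cyclohex-2-en-1-one (racemic) | COC1CCC(=O)C(CC=C(C)C)=C1O[Si](C)(C)C(C)(C)C
F9 | step 4 | 3-(tert-butyldimethylsilyloxy)-6-[1-hydroxy-2-(phenylselanyl)ethyl]-4-methoxy-2-(3-methylbut-2-en-1-yl)cyclohex-2-en-1-one (diastereomer mixture) | COC1CC(C(O)C[Se]c2ccccc2)C(=O)C(CC=C(C)C)=C1O[Si](C)(C)C(C)(C)C
F10 | step 4 | 3-(tert-butyldimethylsilyloxy)-6-ethenyl-4-methoxy-2-(3-methylbut-2-en-1-yl)cyclohex-2-en-1-one (diastereomer mixture) | COC1CC(C=C)C(=O)C(CC=C(C)C)=C1O[Si](C)(C)C(C)(C)C
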